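**Target (15):** (2S,4R,6S)-2-(4-hydroxy-3,5-dimethoxyphenyl)-6-[2-(4-hydroxy-3-methoxyphenyl)ethyl]oxan-4-ol, all-cis. Chain numbering used throughout: C1 carries ring A (4-hydroxy-3,5-dimethoxyphenyl), C3 the hydroxyl, C5 the ring oxygen, C7 ring C (4-hydroxy-3-methoxyphenyl); ring B is the oxane O–C1–C2–C3–C4–C5. In chain locants the target is 1S,3R,5S.

## The problem

The target 15 is a 1,7-diarylheptanoid in which an oxygen bridges C1 and C5. Ring B is an oxane that carries ring A on C1, a free hydroxyl on C3 and, on C5, the C6–C7 arm that ends in ring C. The three stereocentres are all cis, so all three substituents are equatorial on one chair. The relative configuration is therefore the thermodynamic one, and the real task is to bring in the absolute configuration and to avoid setting any centre kinetically the wrong way. Read as an open chain, C3 and C5 form an anti-1,3-diol, and once these two are fixed they can control C1 if the ring closure is reversible or passes through a chair. The feature that makes the key step possible is the C1–O bond of ring B: C1 is benzylic to ring A and para to its free hydroxyl, so ring A can be oxidised to a para-quinone methide in which C1 is a planar electrophilic carbon. The two methoxy groups of ring A stabilise this quinone methide and make it symmetrical, so it has no E/Z isomers. Sensitive points are the para-hydroxybenzylic ether (it ionises under strong acid or hot base), the oxidisable phenols, and the benzylic methylene C7 next to ring C, which any oxidation must leave alone; cationic closures at C1 are prone to scrambling because ring A stabilises the cation so well.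

## Retrosynthesis

**15 from 14.** Only the triisopropylsilyl ether on the oxygen of ring C is removed. Its purpose is to make ring C unable to form a quinone methide, so that ring A is the only oxidisable phenol in the key step. Fluoride removes it without acid or strong base, which the C1–O bond would not tolerate.

**14 from 12 (through 13).** The O–C1 bond is cut and C1 is taken back to a plain methylene. Cutting O–C5 instead would need an invertive displacement at a secondary carbinol, and cutting ring C–C bonds leads to the oxocarbenium chemistry that ring A makes unreliable. The precursor 12 has no ring B and only two stereocentres. The forward reaction must oxidise ring A to quinone methide 13, then add the C5 hydroxyl to C1. It needs site selectivity (ring A, not ring C), six- over four-membered closure, and the cis outcome at C1, which chair closure and reversibility should both deliver.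

**12 from 9.** Both carbinol centres are erased to give the achiral 1,3-diketone 9. Diol 12 is C2-symmetric but for one methoxy group, so one chiral catalyst can set both centres in a Noyori hydrogenation, with the anti relation coming from catalyst control in each reduction. Aldol routes would set one centre at a time and need a separate anti-reduction. Note that C3 is S in 12 and R in 14 and 15 only because the CIP priorities change on ring closure; no bond at C3 is touched.

**9 from 6, 6 from 5 and 2, 5 from 3 and 4, 2 from 1.** The C1–C2 and C6–C7 bonds are cut as C=C bonds of the curcuminoid 6, which is assembled by two boron-templated aldol condensations on pentane-2,4-dione 3. Syringaldehyde 4 (free phenol tolerated) goes on first to give 5, then the silylated vanillin 2, made in one step from vanillin 1. Hydrogenation of the two alkenes of 6 gives 9. All starting materials are cheap aromatic aldehydes and acetylacetone.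

## Roads not taken

**Alternative 1:** Prins cyclisation, the most obvious route. Cut O–C1, C1–C2 and the C3–O bond. The homoallylic alcohol A1 (from an asymmetric allylation) and the benzylated syringaldehyde A2 would be condensed under acid to the all-cis oxanol A3, then debenzylated. The oxocarbenium ion conjugated with ring A is stabilised and slow to cyclise, which gives the competing 2-oxonia-Cope rearrangement time to exchange the allyl group between the partners (symmetrical tetrahydropyrans, erosion of ee). Both phenols must be protected, and a separate asymmetric step is needed for one centre only. The chosen plan never generates a cation at C1 under irreversible conditions and sets two centres with one catalyst.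

**Alternative 2:** intramolecular oxa-Michael addition. Cut O–C1 at the enone oxidation level. The hydroxy enone A4 (from an asymmetric methyl-ketone aldol) would close 6-endo to the cis oxan-4-one A5, followed by ketone reduction. The β-carbon of an enone conjugated with an electron-rich ring A is a poor acceptor, the closure is reversible, and the β-hydroxy ketone can undergo retro-aldol cleavage. C3 then needs a third, separate stereo-setting step, and methyl-ketone aldols rarely match the selectivity of diketone hydrogenation.

**Alternative 3:** asymmetric hetero-Diels–Alder reaction. Cut O–C5 and C3–C4. Aldehyde A6 and diene A7 with a chiral Lewis acid would give dihydropyranone A8, which sets only C5. Ring A must then be added at C1, and conjugate addition to such enones proceeds by axial attack to the 1,5-trans isomer, the wrong one. Correcting this (arylation at the enone level, hydrogenation, ketone reduction) adds three further selective steps, whereas in the chosen plan C1 follows from C3 and C5 under thermodynamic control.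

Key step: step 6

Assumption: 1, 3, 4 and all reagents are taken as commercial; the 1,3-diketones 5–9 are drawn as diketo tautomers although they exist largely as enols.

## Route

Step 1
Reactants: 1 vanillin (4-hydroxy-3-methoxybenzaldehyde)
Product: 2 3-methoxy-4-[(triisopropylsilyl)oxy]benzaldehyde
Conditions: TIPSCl, imidazole, DMF, rt
Reagents that add atoms: chlorotriisopropylsilane (TIPSCl), CC(C)[Si](Cl)(C(C)C)C(C)C
Why: Standard phenol silylation; the bulky aryl silyl ether should survive amine/boron condensation, both hydrogenations and Ag2O, and it blocks quinone methide formation on ring C.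

Step 2
Reactants: 3 pentane-2,4-dione (3 equiv), 4 syringaldehyde (4-hydroxy-3,5-dimethoxybenzaldehyde)
Product: 5 (5E)-6-(4-hydroxy-3,5-dimethoxyphenyl)hex-5-ene-2,4-dione
Conditions: B2O3, EtOAc, 75 °C; then 4, B(OBu)3, nBuNH2 (cat., slow addition), 75 °C; then 0.4 M aq. HCl, 60 °C
Reagents that add atoms: none
Why: Boron-templated aldol condensation (Pabon conditions): boron chelation of the diketone enol blocks Knoevenagel reaction at the central carbon and directs the amine-catalysed condensation to a methyl group; excess 3 should suppress double condensation and the alkene forms E.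

Step 3
Reactants: 5 (5E)-6-(4-hydroxy-3,5-dimethoxyphenyl)hex-5-ene-2,4-dione, 2 3-methoxy-4-[(triisopropylsilyl)oxy]benzaldehyde
Product: 6 (1E,6E)-1-(4-hydroxy-3,5-dimethoxyphenyl)-7-{3-methoxy-4-[(triisopropylsilyl)oxy]phenyl}hepta-1,6-diene-3,5-dione
Conditions: B2O3, B(OBu)3, nBuNH2 (cat.), EtOAc, 75 °C; then 10% aq. AcOH, 50 °C
Reagents that add atoms: none
Why: Second boron-templated aldol condensation at the remaining methyl group of 5, the usual stepwise way to unsymmetrical curcuminoids; mild acetic acid hydrolysis of the boron chelate spares the silyl ether.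

Step 4
Reactants: 6 (1E,6E)-1-(4-hydroxy-3,5-dimethoxyphenyl)-7-{3-methoxy-4-[(triisopropylsilyl)oxy]phenyl}hepta-1,6-diene-3,5-dione
Product: 9 1-(4-hydroxy-3,5-dimethoxyphenyl)-7-{3-methoxy-4-[(triisopropylsilyl)oxy]phenyl}heptane-3,5-dione, via hept-1-ene-3,5-dione 7 (not isolated), via hept-6-ene-3,5-dione 8 (not isolated)
Conditions: H2 (1 atm), 10% Pd/C, EtOAc, rt
Reagents that add atoms: none
Why: Heterogeneous hydrogenation of the two conjugated alkenes, as in the conversion of curcuminoids into their tetrahydro derivatives; the enolised diketone and the aryl silyl ether should be untouched in ethyl acetate.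

Step 5
Reactants: 9 1-(4-hydroxy-3,5-dimethoxyphenyl)-7-{3-methoxy-4-[(triisopropylsilyl)oxy]phenyl}heptane-3,5-dione
Product: 12 (3S,5S)-1-(4-hydroxy-3,5-dimethoxyphenyl)-7-{3-methoxy-4-[(triisopropylsilyl)oxy]phenyl}heptane-3,5-diol, via 5-hydroxyheptan-3-one 10 (not isolated), via 3-hydroxyheptan-5-one 11 (not isolated)
Conditions: H2 (50 atm), [RuCl(p-cymene)((S)-BINAP)]Cl (1 mol%), MeOH, 50 °C
Reagents that add atoms: none
Why: Noyori asymmetric hydrogenation of a β-diketone: each carbonyl is reduced through a chelated ruthenium hydride, the (S)-ligand giving the S carbinol (by analogy with (R)-BINAP giving (R,R)-pentane-2,4-diol), and the second reduction of 10 or 11 is again catalyst-controlled, hence the anti (3S,5S)-diol; the double reduction should also raise the ee, since the minor enantiomer of the first reduction is diverted into the separable syn diastereomer.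

Step 6
Reactants: 12 (3S,5S)-1-(4-hydroxy-3,5-dimethoxyphenyl)-7-{3-methoxy-4-[(triisopropylsilyl)oxy]phenyl}heptane-3,5-diol
Product: 14 (2S,4R,6S)-2-(4-hydroxy-3,5-dimethoxyphenyl)-6-(2-{3-methoxy-4-[(triisopropylsilyl)oxy]phenyl}ethyl)oxan-4-ol, via para-quinone methide 13 (not isolated)
Conditions: Ag2O (3 equiv), CH2Cl2 (0.01 M), 0 °C to rt, dark; filter (Celite); then (PhO)2P(O)OH (5 mol%), 0 °C to rt
Reagents that add atoms: none
Why: Ag2O removes two electrons and two protons from ring A (phenoxyl radical, then loss of a benzylic C1–H), turning the 4-alkyl-2,6-dimethoxyphenol into para-quinone methide 13 with C1 sp2; a trace of acid then activates the dienone, the C5 hydroxyl adds to C1 in an oxa-1,6-conjugate addition and ring A rearomatises. The closest known reaction types are the Ag2O oxidation of 4-alkyl-2,6-dimethoxyphenols to quinone methides followed by acid-promoted intramolecular 1,6-addition, and the oxidative cyclisation of 4-(hydroxyalkyl)phenols to 2-aryl cyclic ethers. Ring B closes in the 6-exo-trig mode (the oxygen on C5 attacks the exocyclic methide carbon C1); the 4-exo closure by the C3 hydroxyl is strained and reversible and should not compete. The new centre C1 is controlled by C3 and C5: in the chair transition state the C5 arm and the C3 hydroxyl of the anti-diol are both equatorial and ring A takes the third equatorial place, giving 1S. Because the para-hydroxybenzylic ether re-ionises under the same acid, any 1R epimer returns to 13 and is funnelled to the all-equatorial isomer, so both faces of the symmetrical 13 lead to one product. Site selectivity (ring A against ring C, C1–H against C7–H) is secured by the silyl ether on ring C, which cannot form a quinone methide. Over-oxidation of the product is limited by filtering off the silver before the acid is added; high dilution disfavours intermolecular addition, and the weak acid and low temperature disfavour tautomerisation of 13 to the 4-hydroxystyrene.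

Step 7
Reactants: 14 (2S,4R,6S)-2-(4-hydroxy-3,5-dimethoxyphenyl)-6-(2-{3-methoxy-4-[(triisopropylsilyl)oxy]phenyl}ethyl)oxan-4-ol
Product: 15 (2S,4R,6S)-2-(4-hydroxy-3,5-dimethoxyphenyl)-6-[2-(4-hydroxy-3-methoxyphenyl)ethyl]oxan-4-ol
Conditions: Bu4NF, AcOH (1.2 equiv each), THF, 0 °C to rt
Reagents that add atoms: none
Why: Fluoride cleavage of the aryl silyl ether; buffering with acetic acid keeps the medium from becoming basic, so the para-hydroxybenzylic C1–O bond is not opened and no stereocentre is touched.

## Compound list

1 | vanillin (4-hydroxy-3-methoxybenzaldehyde) | COc1cc(C=O)ccc1O | starting material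
2 | 3-methoxy-4-[(triisopropylsilyl)oxy]benzaldehyde | COc1cc(C=O)ccc1O[Si](C(C)C)(C(C)C)C(C)C | intermediate
3 | pentane-2,4-dione | CC(=O)CC(C)=O | starting material
4 | syringaldehyde (4-hydroxy-3,5-dimethoxybenzaldehyde) | COc1cc(C=O)cc(OC)c1O | starting material
5 | (5E)-6-(4-hydroxy-3,5-dimethoxyphenyl)hex-5-ene-2,4-dione | CC(=O)CC(=O)/C=C/c1cc(OC)c(O)c(OC)c1 | intermediate
6 | (1E,6E)-1-(4-hydroxy-3,5-dimethoxyphenyl)-7-{3-methoxy-4-[(triisopropylsilyl)oxy]phenyl}hepta-1,6-diene-3,5-dione | COc1cc(/C=C/C(=O)CC(=O)/C=C/c2cc(OC)c(O)c(OC)c2)ccc1O[Si](C(C)C)(C(C)C)C(C)C | intermediate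
7 | (1E)-1-(4-hydroxy-3,5-dimethoxyphenyl)-7-{3-methoxy-4-[(triisopropylsilyl)oxy]phenyl}hept-1-ene-3,5-dione | COc1cc(CCC(=O)CC(=O)/C=C/c2cc(OC)c(O)c(OC)c2)ccc1O[Si](C(C)C)(C(C)C)C(C)C | intermediate
8 | (6E)-1-(4-hydroxy-3,5-dimethoxyphenyl)-7-{3-methoxy-4-[(triisopropylsilyl)oxy]phenyl}hept-6-ene-3,5-dione | COc1cc(/C=C/C(=O)CC(=O)CCc2cc(OC)c(O)c(OC)c2)ccc1O[Si](C(C)C)(C(C)C)C(C)C | intermediate
9 | 1-(4-hydroxy-3,5-dimethoxyphenyl)-7-{3-methoxy-4-[(triisopropylsilyl)oxy]phenyl}heptane-3,5-dione | COc1cc(CCC(=O)CC(=O)CCc2cc(OC)c(O)c(OC)c2)ccc1O[Si](C(C)C)(C(C)C)C(C)C | intermediate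
10 | (5S)-5-hydroxy-1-(4-hydroxy-3,5-dimethoxyphenyl)-7-{3-methoxy-4-[(triisopropylsilyl)oxy]phenyl}heptan-3-one | COc1cc(CC[C@H](O)CC(=O)CCc2cc(OC)c(O)c(OC)c2)ccc1O[Si](C(C)C)(C(C)C)C(C)C | intermediate
11 | (3S)-3-hydroxy-1-(4-hydroxy-3,5-dimethoxyphenyl)-7-{3-methoxy-4-[(triisopropylsilyl)oxy]phenyl}heptan-5-one (chain numbering kept) | COc1cc(CCC(=O)C[C@@H](O)CCc2cc(OC)c(O)c(OC)c2)ccc1O[Si](C(C)C)(C(C)C)C(C)C | intermediate
12 | (3S,5S)-1-(4-hydroxy-3,5-dimethoxyphenyl)-7-{3-methoxy-4-[(triisopropylsilyl)oxy]phenyl}heptane-3,5-diol | COc1cc(CC[C@H](O)C[C@@H](O)CCc2cc(OC)c(O)c(OC)c2)ccc1O[Si](C(C)C)(C(C)C)C(C)C | intermediate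
13 | 4-[(3S,5S)-3,5-dihydroxy-7-{3-methoxy-4-[(triisopropylsilyl)oxy]phenyl}heptylidene]-2,6-dimethoxycyclohexa-2,5-dien-1-one | COc1cc(CC[C@H](O)C[C@@H](O)CC=C2C=C(OC)C(=O)C(OC)=C2)ccc1O[Si](C(C)C)(C(C)C)C(C)C | intermediate
14 | (2S,4R,6S)-2-(4-hydroxy-3,5-dimethoxyphenyl)-6-(2-{3-methoxy-4-[(triisopropylsilyl)oxy]phenyl}ethyl)oxan-4-ol | COc1cc(CC[C@H]2C[C@@H](O)C[C@@H](c3cc(OC)c(O)c(OC)c3)O2)ccc1O[Si](C(C)C)(C(C)C)C(C)C | intermediate
15 | (2S,4R,6S)-2-(4-hydroxy-3,5-dimethoxyphenyl)-6-[2-(4-hydroxy-3-methoxyphenyl)ethyl]oxan-4-ol | COc1cc(CC[C@H]2C[C@@H](O)C[C@@H](c3cc(OC)c(O)c(OC)c3)O2)ccc1O | target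

## Step count and risks

Total step count: 7. Longest linear sequence: 6 steps (steps 2 to 7, from 3 and 4); step 1 is a one-step branch.

**Step 6 (key step).** The most likely failures are two. First, a second oxidation of the newly formed benzylic ether at C1 may occur if ring closure is already fast on the silver surface. Second, 13 may tautomerise to the 4-hydroxystyrene, after which acid-induced loss of the now allylic C3 hydroxyl would follow. The fallback makes the over-oxidation deliberate and sets C1 by hydride delivery instead. It sets out from 12: DDQ (2.2 equiv) in CH2Cl2/H2O should take C1 to the ketone level and give (3R,5S)-3,5-dihydroxy-1-(4-hydroxy-3,5-dimethoxyphenyl)-7-{3-methoxy-4-[(triisopropylsilyl)oxy]phenyl}heptan-1-one F1, which closes to the lactol (4R,6S)-2-(4-hydroxy-3,5-dimethoxyphenyl)-6-(2-{3-methoxy-4-[(triisopropylsilyl)oxy]phenyl}ethyl)oxane-2,4-diol F2. Reductive etherification with Et3SiH and CF3CO2H in CH2Cl2 at −40 °C then reduces the cyclic oxocarbenium ion by axial hydride attack, which places ring A equatorial, and the route is rejoined at 14.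

**Step 3.** Under the amine/boron conditions, retro-aldol cleavage and re-condensation can exchange the aryl groups and give symmetrical curcuminoids, and the silyl ether may be partly lost during hydrolysis of the chelate. The fallback forms the C6–C7 bond by alkylation instead of condensation and sets out from 5 and 2. Hydrogenation of 5 (H2, Pd/C) should give 6-(4-hydroxy-3,5-dimethoxyphenyl)hexane-2,4-dione F3. Reduction of 2 with NaBH4 gives {3-methoxy-4-[(triisopropylsilyl)oxy]phenyl}methanol F4, and an Appel reaction (CBr4, PPh3) gives [4-(bromomethyl)-2-methoxyphenoxy]triisopropylsilane F5. The phenoxide-dianion of F3 (LiN(iPr)2, 3.1 equiv, THF, −78 to 0 °C) should be alkylated by F5 at the terminal methyl carbon, the most basic site. This gives 9 directly, so step 4 is also bypassed.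

**Step 2.** Double condensation to the symmetrical bis-adduct can compete with the wanted mono-condensation and complicate purification. The fallback builds 5 in the opposite order and sets out from 4. Claisen–Schmidt condensation with acetone (NaOH, aqueous acetone) gives (3E)-4-(4-hydroxy-3,5-dimethoxyphenyl)but-3-en-2-one F6. Claisen acylation of its methyl group with ethyl acetate (NaH, THF) then comes back to the route at 5.

**Step 5.** Incomplete catalyst control in the second reduction would give some syn diol, and the strongly enolised, phenol-bearing diketone may hydrogenate slowly. The fallback changes the source of the second stereocentre from catalyst to substrate and sets out from 9. The hydrogenation is interrupted at the hydroxy ketone stage (lower pressure, shorter time), and 10 and 11 are isolated together. The remaining carbonyl is reduced by Evans–Saksena reduction (Me4NBH(OAc)3, MeCN/AcOH, −30 °C), where intramolecular hydride delivery gives the 1,3-anti diol. Both 10 and 11 converge on 12, where the route is rejoined; no new compound is made.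

## Further compounds

F1 | step 6 | (3R,5S)-3,5-dihydroxy-1-(4-hydroxy-3,5-dimethoxyphenyl)-7-{3-methoxy-4-[(triisopropylsilyl)oxy]phenyl}heptan-1-one | COc1cc(CC[C@H](O)C[C@@H](O)CC(=O)c2cc(OC)c(O)c(OC)c2)ccc1O[Si](C(C)C)(C(C)C)C(C)C
F2 | step 6 | (4R,6S)-2-(4-hydroxy-3,5-dimethoxyphenyl)-6-(2-{3-methoxy-4-[(triisopropylsilyl)oxy]phenyl}ethyl)oxane-2,4-diol (anomeric mixture) | COc1cc(CC[C@H]2C[C@@H](O)CC(O)(c3cc(OC)c(O)c(OC)c3)O2)ccc1O[Si](C(C)C)(C(C)C)C(C)C
F3 | step 3 | 6-(4-hydroxy-3,5-dimethoxyphenyl)hexane-2,4-dione | CC(=O)CC(=O)CCc1cc(OC)c(O)c(OC)c1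
F4 | step 3 | {3-methoxy-4-[(triisopropylsilyl)oxy]phenyl}methanol | COc1cc(CO)ccc1O[Si](C(C)C)(C(C)C)C(C)C
F5 | step 3 | [4-(bromomethyl)-2-methoxyphenoxy]triisopropylsilane | COc1cc(CBr)ccc1O[Si](C(C)C)(C(C)C)C(C)C
F6 | step 2 | (3E)-4-(4-hydroxy-3,5-dimethoxyphenyl)but-3-en-2-one | CC(=O)/C=C/c1cc(OC)c(O)c(OC)c1
F0 | step 5 | none | none
A1 | alternative 1 | (3S)-1-[4-(benzyloxy)-3-methoxyphenyl]hex-5-en-3-ol | COc1cc(CC[C@H](O)CC=C)ccc1OCc1ccccc1
A2 | alternative 1 | 4-(benzyloxy)-3,5-dimethoxybenzaldehyde | COc1cc(C=O)cc(OC)c1OCc1ccccc1
A3 | alternative 1 | (2S,4R,6S)-2-[4-(benzyloxy)-3,5-dimethoxyphenyl]-6-{2-[4-(benzyloxy)-3-methoxyphenyl]ethyl}oxan-4-ol | COc1cc(CC[C@H]2C[C@@H](O)C[C@@H](c3cc(OC)c(OCc4ccccc4)c(OC)c3)O2)ccc1OCc1ccccc1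
A4 | alternative 2 | (1E,5S)-1-[4-(benzyloxy)-3,5-dimethoxyphenyl]-7-[4-(benzyloxy)-3-methoxyphenyl]-5-hydroxyhept-1-en-3-one | COc1cc(CC[C@H](O)CC(=O)/C=C/c2cc(OC)c(OCc3ccccc3)c(OC)c2)ccc1OCc1ccccc1
A5 | alternative 2 | (2S,6S)-2-[4-(benzyloxy)-3,5-dimethoxyphenyl]-6-{2-[4-(benzyloxy)-3-methoxyphenyl]ethyl}oxan-4-one | COc1cc(CC[C@H]2CC(=O)C[C@@H](c3cc(OC)c(OCc4ccccc4)c(OC)c3)O2)ccc1OCc1ccccc1
A6 | alternative 3 | 3-[4-(benzyloxy)-3-methoxyphenyl]propanal | COc1cc(CCC=O)ccc1OCc1ccccc1
A7 | alternative 3 | (1E)-1-methoxy-3-(trimethylsilyloxy)buta-1,3-diene | CO/C=C/C(=C)O[Si](C)(C)C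
A8 | alternative 3 | (2S)-2-{2-[4-(benzyloxy)-3-methoxyphenyl]ethyl}-2,3-dihydro-4H-pyran-4-one | COc1cc(CC[C@H]2CC(=O)C=CO2)ccc1OCc1ccccc1
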